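**Retrosynthetic overview**
- Target 18 ⇐ C4-formyl butenolide 17 (Pinnick oxidation) ⇐ triene 15. One ozonolysis turns the C4 vinyl group into the C4 formyl group and the terminal isopropenyl group into the methyl ketone, so no protecting group is needed.
- The strategy rests on the furanone ring O1–C2(=O)–C3(CH3)=C4–C5. The unit C5–C4=C3–CH3 is a but-2-ynyl carbinol; a carbon substituent at C4 and the C2 carboxyl at C3 must be added anti across its triple bond, so that C2 lies cis to the C5 oxygen and can close the only ring.
- 15 ⇐ (S)-propargylic alcohol 10 + vinylmagnesium chloride 11 + carbon dioxide 12: alkoxide-directed anti-carbomagnesiation (C4–vinyl), carboxylation (C2–C3), lactonisation (O1–C2). The furanone is the only ring and is formed here.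
- 10 ⇐ ynone 9 (asymmetric transfer hydrogenation sets C5) ⇐ Weinreb amide 7 + prop-1-ynylmagnesium bromide 8 ⇐ acid 5 ⇐ 12-bromododecanoic acid 1 + 4-bromo-2-methylbut-1-ene 2 (copper-catalysed alkyl–alkyl coupling).

Key step: step 5

Remark on the chemistry: the side-chain methyl ketone is carried as an isolated isopropenyl group, assumed inert to the Grignard reagents, the ruthenium hydride and cold dilute acid; it is unveiled in the same ozonolysis that converts the C4 vinyl group.

**Step 1**
Reactants: 1 12-bromododecanoic acid; 2 4-bromo-2-methylbut-1-ene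
Product: 5 15-methylhexadec-15-enoic acid, via 3-methylbut-3-enylmagnesium bromide 3 (not isolated), via chloromagnesium 12-bromododecanoate 4 (not isolated)
Conditions: 2, Mg, THF, rt; 1, MeMgCl (1.0 equiv), THF, −20 °C; then 3 (1.5 equiv), Li2CuCl4 (3 mol %), −20 °C → rt; 1 M HCl
Reagents that add atoms: none
Why: Copper-catalysed alkyl–alkyl cross-coupling of a primary Grignard reagent with a primary bromide (Kochi coupling with Li2CuCl4) is fast at −20 °C, a temperature at which the chloromagnesium carboxylate is not attacked, and the 1,1-disubstituted alkene takes no part.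

**Step 2**
Reactants: 5 15-methylhexadec-15-enoic acid
Product: 7 N-methoxy-N,15-dimethylhexadec-15-enamide, via acyl imidazole 6 (not isolated)
Conditions: CDI, CH2Cl2, rt; then MeNH(OMe)·HCl, rt
Reagents that add atoms: N,O-dimethylhydroxylamine hydrochloride, CNOC.Cl
Why: Activation of the acid as its acyl imidazole and aminolysis by N,O-dimethylhydroxylamine (Weinreb amide formation) runs at room temperature without strong acid or base, so the alkene is untouched.

**Step 3**
Reactants: 7 N-methoxy-N,15-dimethylhexadec-15-enamide; 8 prop-1-ynylmagnesium bromide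
Product: 9 18-methylnonadec-18-en-2-yn-4-one
Conditions: 8 (0.5 M in THF, 1.5 equiv), THF, 0 °C → rt; inverse quench into 1 M HCl, 0 °C
Reagents that add atoms: none
Why: Weinreb ketone synthesis: the magnesium chelate of the tetrahedral adduct survives until the quench, so the alkynyl Grignard reagent adds only once, and the inverse acid quench protonates the freed hydroxylamine before it can add to the ynone.

**Step 4**
Reactants: 9 18-methylnonadec-18-en-2-yn-4-one
Product: 10 (S)-18-methylnonadec-18-en-2-yn-4-ol
Conditions: Ru[(S,S)-TsDPEN](p-cymene) (1 mol %), i-PrOH, rt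
Reagents that add atoms: none
Why: Noyori asymmetric transfer hydrogenation: in the six-membered Ru–H/N–H transition state the alkynyl group takes the position next to the η6-arene that an aryl group normally takes, so the (S,S)-catalyst should give the (S)-carbinol (the future C5), the reduction of an ynone by 2-propanol is practically irreversible, and the isolated alkene and the alkyne are not reduced.

**Step 5**
Reactants: 10 (S)-18-methylnonadec-18-en-2-yn-4-ol; 11 vinylmagnesium chloride; 12 carbon dioxide
Product: 15 (S)-3-methyl-5-(14-methylpentadec-14-en-1-yl)-4-vinylfuran-2(5H)-one, via oxamagnesole chelate 13 (not isolated), via Z-hydroxy acid 14 (not isolated)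
Conditions: 11 (4.5 equiv), THF–cyclohexane, reflux; then 12 (dry gas), −20 °C → rt; then 2 M HCl, 0 °C → rt
Reagents that add atoms: none
Why: The first equivalent of 11 deprotonates 10 (ethene is lost), and the magnesium alkoxide guides a second vinylmagnesium unit to the alkyne so that vinyl bonds to the proximal carbon C4 and magnesium to C3 inside the five-membered oxamagnesole 13, a net anti addition across C3≡C4; this is the known magnesium-mediated anti-carbometalation of propargylic alcohols with vinyl Grignard reagents. Carbon dioxide inserts into the C3–Mg bond with retention of alkene geometry (C2–C3 bond), so the carboxyl group of 14 lies cis to the C5 hydroxyl. On acidification the only ring closes by 5-exo-trig attack of the C5 oxygen on the carboxyl carbon (O1–C2, lactonisation with loss of water). No stereocentre is created; C5, set in step 4, has no bond broken and keeps its (S) configuration. The step needs proximal regioselectivity and anti geometry, and both are secured by the C5 alkoxide chelate, because only C3 can carry magnesium within a five-membered ring. The butenolide appears only after the basic reagents are quenched, and the remote 1,1-disubstituted alkene is inert to the Grignard reagent and to cold dilute acid.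

**Step 6**
Reactants: 15 (S)-3-methyl-5-(14-methylpentadec-14-en-1-yl)-4-vinylfuran-2(5H)-one
Product: 17 (S)-4-methyl-5-oxo-2-(14-oxopentadecyl)-2,5-dihydrofuran-3-carbaldehyde, via bis-ozonide 16 (not isolated)
Conditions: O3/O2 (metered, ca. 2 equiv), CH2Cl2, −78 °C; then PPh3, −78 °C → rt
Reagents that add atoms: ozone, [O-][O+]=O
Why: Ozonolysis with reductive work-up: electrophilic ozone should cleave the isolated 1,1-disubstituted alkene and the terminal vinyl group of the dienoate far faster than the tetrasubstituted ring alkene, which the lactone carbonyl deactivates, and triphenylphosphine reduces the ozonides without base so that C5 is not epimerised.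

**Step 7**
Reactants: 17 (S)-4-methyl-5-oxo-2-(14-oxopentadecyl)-2,5-dihydrofuran-3-carbaldehyde
Product: 18 (S)-4-methyl-5-oxo-2-(14-oxopentadecyl)-2,5-dihydrofuran-3-carboxylic acid
Conditions: NaClO2, NaH2PO4, 2-methylbut-2-ene, t-BuOH/H2O, 0 °C → rt
Reagents that add atoms: sodium chlorite, [Na+].[O-]Cl=O
Why: Pinnick (Lindgren) oxidation: chlorous acid adds to the formyl group and the adduct fragments to the carboxylic acid at pH 3–4, 2-methylbut-2-ene removes the hypochlorous acid, and the ketone, the electron-poor ring alkene and the C5 stereocentre should not be affected.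

**Compound list**
1 | 12-bromododecanoic acid | OC(=O)CCCCCCCCCCCBr | starting material
2 | 4-bromo-2-methylbut-1-ene | CC(=C)CCBr | starting material
3 | 3-methylbut-3-enylmagnesium bromide | CC(=C)CC[Mg]Br | intermediate
4 | chloromagnesium 12-bromododecanoate | BrCCCCCCCCCCCC(=O)O[Mg]Cl | intermediate
5 | 15-methylhexadec-15-enoic acid | CC(=C)CCCCCCCCCCCCCC(=O)O | intermediate
6 | 1-(15-methylhexadec-15-enoyl)imidazole (acyl imidazole) | CC(=C)CCCCCCCCCCCCCC(=O)n1ccnc1 | intermediate
7 | N-methoxy-N,15-dimethylhexadec-15-enamide | CC(=C)CCCCCCCCCCCCCC(=O)N(C)OC | intermediate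
8 | prop-1-ynylmagnesium bromide | CC#C[Mg]Br | starting material
9 | 18-methylnonadec-18-en-2-yn-4-one | CC(=C)CCCCCCCCCCCCCC(=O)C#CC | intermediate
10 | (S)-18-methylnonadec-18-en-2-yn-4-ol | CC#C[C@@H](O)CCCCCCCCCCCCCC(C)=C | intermediate
11 | vinylmagnesium chloride | C=C[Mg]Cl | starting material
12 | carbon dioxide | O=C=O | starting material
13 | (S)-3-methyl-5-(14-methylpentadec-14-en-1-yl)-4-vinyl-2,5-dihydro-1,2-oxamagnesole (oxamagnesole chelate) | C=CC1=C(C)[Mg]O[C@H]1CCCCCCCCCCCCCC(C)=C | intermediate
14 | (S,Z)-4-hydroxy-2,18-dimethyl-3-vinylnonadeca-2,18-dienoic acid (Z-hydroxy acid) | C=C/C([C@@H](O)CCCCCCCCCCCCCC(C)=C)=C(\C)C(=O)O | intermediate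
15 | (S)-3-methyl-5-(14-methylpentadec-14-en-1-yl)-4-vinylfuran-2(5H)-one | C=CC1=C(C)C(=O)O[C@H]1CCCCCCCCCCCCCC(C)=C | intermediate
16 | (S)-3-methyl-5-[13-(3-methyl-1,2,4-trioxolan-3-yl)tridecyl]-4-(1,2,4-trioxolan-3-yl)furan-2(5H)-one (bis-ozonide, mixture at the trioxolane carbons) | CC1(CCCCCCCCCCCCC[C@@H]2OC(=O)C(C)=C2C3OCOO3)OCOO1 | intermediate
17 | (S)-4-methyl-5-oxo-2-(14-oxopentadecyl)-2,5-dihydrofuran-3-carbaldehyde | CC(=O)CCCCCCCCCCCCC[C@@H]1OC(=O)C(C)=C1C=O | intermediate
18 | (S)-4-methyl-5-oxo-2-(14-oxopentadecyl)-2,5-dihydrofuran-3-carboxylic acid | CC(=O)CCCCCCCCCCCCC[C@@H]1OC(=O)C(C)=C1C(=O)O | target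

**Step count**
Total step count: 7. Longest linear sequence: 7 steps (1 or 2 → 5 → 7 → 9 → 10 → 15 → 17 → 18).

**Steps most likely to fail**

Step 5 (key step). The carbomagnesiation may stall on the secondary alkoxide, the alkenylmagnesium may be protonated before it takes up carbon dioxide, or the product diene may dimerise on concentration. The fallback assembles the same ring by conjugate addition with the polarity reversed; it sets out from Weinreb amide 7 and comes back at butenolide 15. DIBAL-H (THF, −78 °C) should reduce 7 to 15-methylhexadec-15-enal F1. Zinc–ProPhenol-catalysed addition of methyl propiolate (Me2Zn, toluene), with the ligand enantiomer that delivers the alkynyl group to the Re face of the aldehyde, should give methyl (S)-4-hydroxy-18-methylnonadec-18-en-2-ynoate F2. Lithium divinylcuprate (THF, −78 °C) should add syn to the ynoate with vinyl at C4, and methyl iodide/HMPA should alkylate the C3–copper bond with retention to give methyl (S,Z)-4-hydroxy-2,18-dimethyl-3-vinylnonadeca-2,18-dienoate F3. Its ester lies cis to the C5 oxygen, so it should lactonise on acid work-up to 15.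

Step 6. Ozone may fail to discriminate between the conjugated vinyl group and the ring alkene, or the cleavage may run past the aldehyde stage. The fallback replaces ozone by dihydroxylation and glycol cleavage; it sets out from 15 and comes back at 17. OsO4 (cat.)/NMO in acetone–water should dihydroxylate only the two terminal alkenes, the tetrasubstituted enoate alkene being too hindered and electron-poor, to give (5S)-4-(1,2-dihydroxyethyl)-5-(14,15-dihydroxy-14-methylpentadecyl)-3-methylfuran-2(5H)-one F4 as a mixture at the new carbinol carbons. NaIO4 (THF–water, neutral) should then cleave both glycols to 17.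

Step 1. The copper-catalysed coupling may be slow on the sparingly soluble carboxylate salt, so that homocoupling and reduction of the Grignard reagent take over. The fallback forms the same C–C bond by sulfone alkylation and reductive desulfonylation; it sets out from 2 and 1 and comes back at acid 5. Bromide 2 with sodium benzenesulfinate (DMF, 60 °C) should give (3-methylbut-3-en-1-yl) phenyl sulfone F5. Its α-lithio derivative (n-BuLi, THF, −78 °C) should be alkylated by the lithium salt of 1 (THF/DMPU) to give 15-methyl-13-(phenylsulfonyl)hexadec-15-enoic acid F6. Sodium amalgam (Na2HPO4, MeOH) should remove the sulfonyl group and give 5.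

**Further compounds**
F1 | step 5 | 15-methylhexadec-15-enal | CC(=C)CCCCCCCCCCCCCC=O
F2 | step 5 | methyl (S)-4-hydroxy-18-methylnonadec-18-en-2-ynoate | COC(=O)C#C[C@@H](O)CCCCCCCCCCCCCC(C)=C
F3 | step 5 | methyl (S,Z)-4-hydroxy-2,18-dimethyl-3-vinylnonadeca-2,18-dienoate | C=C/C([C@@H](O)CCCCCCCCCCCCCC(C)=C)=C(\C)C(=O)OC
F4 | step 6 | (5S)-4-(1,2-dihydroxyethyl)-5-(14,15-dihydroxy-14-methylpentadecyl)-3-methylfuran-2(5H)-one | CC(O)(CO)CCCCCCCCCCCCC[C@@H]1OC(=O)C(C)=C1C(O)CO
F5 | step 1 | (3-methylbut-3-en-1-yl) phenyl sulfone | CC(=C)CCS(=O)(=O)c1ccccc1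
F6 | step 1 | 15-methyl-13-(phenylsulfonyl)hexadec-15-enoic acid | CC(=C)CC(CCCCCCCCCCCC(=O)O)S(=O)(=O)c1ccccc1
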